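**Plan**
1. Locants: decalin C1 (CMe2), C2 (side chain), C3 (CMe), C4 (CH2), C4a, C5H=C6Me, C7, C8, C8a; dioxane C3'–C6'; acid Cα. Cuts: the methyl ester last; then C2–CH2 (B-alkyl Suzuki) to give enol triflate 12 and vinyl-dioxane 24; in 12 the C4–C4a bond is cut and C4a is re-bonded to C2. This shrinks ring B (C1–C2–C3–C4–C4a–C8a) to cyclobutanol 8, which carries C3/C4 as an isopropenyl group.
2. Enabling feature: C4a is allylic to the ring-A olefin C5=C6, so it can leave C2 as an allyl anion. C1 is quaternary, and C2=C3 is the only possible enolate of the ring-B ketone. A 1,3-shift of C4a from C2 to C4 therefore gives ring B, the cis fusion and the olefin position in one event.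
3. Forward, decalin half: Diels–Alder (ring A inside a bicyclo[2.2.2]octene), then ketone, gem-dimethyl, photochemical 1,3-acyl shift (cyclobutanone fused to ring A), isopropenyl carbinol, and four-to-six ring expansion with triflation.
4. Forward, peroxide half: (S)-2-methylglycidol, epoxy aldehyde, cis-β-lactone (Cα–C3' bond), perhydrolysis (C6'–OOH), O–C3' closure of the 1,2-dioxane, then CHO and vinyl. The halves are joined by hydroboration/Suzuki coupling and the ester is saponified.
5. Stereochemistry: C8a comes from the catalyst-controlled Diels–Alder reaction and is relayed to C4a by two tether-bound shifts. C6' comes from the chiral pool and is inverted once, in the perhydrolysis. Cα and C3' come from the alkaloid-catalysed ketene–aldehyde cycloaddition, and C3' is inverted once, in the ring closure.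

Key step: step 6

Assumption: the sense of induction of the two chiral catalysts (steps 1 and 10) is taken by analogy with the parent substrates (cyclohexadiene/acrolein; linear aldehyde/methylketene); if either were opposite, the mirror-image imidazolidinone or O-trimethylsilylquinidine would be used.

**Step 1**
Reactants: 1 1-methylcyclohexa-1,3-diene; 2 acrolein
Product: 3 (1R,2R,4R)-1-methylbicyclo[2.2.2]oct-5-ene-2-carbaldehyde (CHO endo, syn to the C5=C6 bridge)
Conditions: (5S)-5-benzyl-2,2,3-trimethylimidazolidin-4-one·HCl (20 mol %), MeCN–H2O 95:5, 23 °C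
Reagents that add atoms: none
Why: Iminium-catalysed enantioselective Diels–Alder reaction in which the donor methyl on the diene terminus directs "ortho" bonding (methyl-bearing carbon to Cα of acrolein) and the benzyl group of the catalyst shields one face of the iminium ion, so the bridgeheads C1/C4 (C4 becomes C8a) are set by the catalyst while the endo/exo centre C2 is erased in step 2.

**Step 2**
Reactants: 3 (1R,2R,4R)-1-methylbicyclo[2.2.2]oct-5-ene-2-carbaldehyde
Product: 4 (1R,4R)-1-methylbicyclo[2.2.2]oct-5-en-2-one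
Conditions: Cu(OAc)2 (5 mol %), 2,2'-bipyridine (5 mol %), DABCO (20 mol %), O2 (1 atm), DMF, 40 °C
Reagents that add atoms: dioxygen, O=O
Why: Copper-catalysed aerobic oxidative deformylation of an α-branched aldehyde (enolate oxygenation, then C–C cleavage of the α-hydroperoxy aldehyde) should expel the formyl carbon as formic acid and leave the ketone without touching the disubstituted olefin or the bridgeheads.

**Step 3**
Reactants: 4 (1R,4R)-1-methylbicyclo[2.2.2]oct-5-en-2-one
Product: 6 (1R,4S)-1,3,3-trimethylbicyclo[2.2.2]oct-5-en-2-one, via monomethyl ketone 5 (not isolated)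
Conditions: KOt-Bu (2.5 equiv), MeI (3 equiv), THF, 0 °C → rt
Reagents that add atoms: iodomethane, CI
Why: Exhaustive enolate alkylation, which should stop cleanly at the gem-dimethyl ketone because C1 is a quaternary bridgehead and only C3 can enolise.

**Step 4**
Reactants: 6 (1R,4S)-1,3,3-trimethylbicyclo[2.2.2]oct-5-en-2-one
Product: 7 (1R,6S)-3,7,7-trimethylbicyclo[4.2.0]oct-2-en-8-one (cis-fused)
Conditions: hν (λ ≈ 300 nm, Pyrex), degassed pentane, rt, stopped at partial conversion (recovered 6 recycled)
Reagents that add atoms: none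
Why: Direct n→π* excitation of the β,γ-unsaturated ketone causes Norrish type I cleavage of C1–C2 (acyl/tertiary allyl radical pair) and recombination at the unhindered CH terminus C5, the photochemical 1,3-acyl shift known for bicyclo[2.2.2]oct-5-en-2-ones, and the acyl carbon stays tied to C4 through CMe2, so the new centre (future C4a) can only form cis to it.

**Step 5**
Reactants: 7 (1R,6S)-3,7,7-trimethylbicyclo[4.2.0]oct-2-en-8-one
Product: 8 (1R,6S,8S)-3,7,7-trimethyl-8-(prop-1-en-2-yl)bicyclo[4.2.0]oct-2-en-8-ol (isopropenyl exo)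
Conditions: CH2=C(Me)MgBr (1.3 equiv), LaCl3·2LiCl (1 equiv), THF, −78 → 0 °C; then H2O
Reagents that add atoms: isopropenylmagnesium bromide, CC(=C)[Mg]Br
Why: Lanthanide-assisted Grignard 1,2-addition to the strained, highly electrophilic cyclobutanone should outrun enolisation at the allylic C1–H and come from the convex face (syn to the bridgehead hydrogens), although this carbinol centre is erased in step 6.

**Step 6**
Reactants: 8 (1R,6S,8S)-3,7,7-trimethyl-8-(prop-1-en-2-yl)bicyclo[4.2.0]oct-2-en-8-ol
Product: 12 (4aR,8aS)-1,1,3,6-tetramethyl-1,4,4a,7,8,8a-hexahydronaphthalen-2-yl trifluoromethanesulfonate, via potassium alkoxide 9 (not isolated), via allylpotassium enone 10 (not isolated), via potassium enolate 11 (not isolated)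
Conditions: KH (1.3 equiv), 18-crown-6 (1.3 equiv), THF, 0 °C → rt; then PhNTf2 (1.4 equiv), 0 °C → rt
Reagents that add atoms: N-phenylbis(trifluoromethanesulfonimide), O=S(=O)(N(c1ccccc1)S(=O)(=O)C(F)(F)F)C(F)(F)F
Why: KH/18-crown-6 converts 8 into the naked alkoxide 9, in which the oxyanion, the cyclobutane strain and the allylic position of C1 (bicyclooctene numbering, next to the ring-A olefin C2=C3) together weaken the C8–C1 bond, so that it heterolyses to the tethered cyclohexenyl anion/isopropenyl ketone pair 10. The former C1 then adds to the nearby CH2 terminus of the enone (6-endo-trig Michael closure), so the four-membered ring C1–C6–C7–C8 takes up the two isopropenyl carbons and becomes six-membered ring B of enolate 11, a net alkoxide-accelerated [1,3]-shift. The closest known reaction types are the oxyanion-accelerated vinylcyclobutane-to-cyclohexene rearrangement and the [1,3] two-carbon ring expansion of potassium 1-vinylcycloalk-3-en-1-olates, and the O-sulfonylation copies that of the 2,2,6-trimethylcyclohexanone enolate. The one stereocentre that is re-made, C4a (decalin numbering), is controlled by C8a, because the three-atom tether hangs from one face of ring A and the new bond must form perpendicular to the allyl plane (pseudoaxial), which a six-membered closure can reach only on the tether's own face, hence cis. The step needs C8–C1 rather than C8–C7 cleavage (allyl versus tertiary alkyl anion), attack through the CH terminus rather than the methyl-bearing terminus of the allyl anion (fused six-membered ring versus bridged eight-membered ring with a new quaternary centre; 1,2-returns to the carbonyl are reversible, and the bicyclo[2.2.2] alkoxide they could give drains by oxy-Cope shift into the same 11), and closure ahead of loss of the side chain. The enolate is formed regiodefined and cannot move because decalin C1 is quaternary, so PhNTf2 fixes the tetrasubstituted C2=C3 olefin as the coupling handle.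

**Step 7**
Reactants: 13 (S)-2-methylglycidol
Product: 14 (2R)-2-methylhex-5-ene-1,2-diol
Conditions: allylMgCl (2.5 equiv), CuI (10 mol %), THF, −30 → 0 °C; then H2O
Reagents that add atoms: allylmagnesium chloride, C=CC[Mg]Cl
Why: Copper-catalysed SN2 opening of the epoxide at its unsubstituted CH2 terminus touches no bond of the stereocentre (and the degenerate Payne shift of the alkoxide returns the same enantiomer), so the future C6' keeps its chiral-pool configuration.

**Step 8**
Reactants: 14 (2R)-2-methylhex-5-ene-1,2-diol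
Product: 16 (2R)-2-(but-3-en-1-yl)-2-methyloxirane, via primary tosylate 15 (not isolated)
Conditions: TsCl (1.05 equiv), powdered KOH (excess), THF, 0 °C → rt
Reagents that add atoms: none
Why: Selective sulfonylation of the primary hydroxyl followed by Williamson-type 3-exo-tet closure by the tertiary alkoxide (one-pot diol-to-epoxide conversion) retains the C–O bond at the stereocentre.

**Step 9**
Reactants: 16 (2R)-2-(but-3-en-1-yl)-2-methyloxirane
Product: 18 3-[(2R)-2-methyloxiran-2-yl]propanal, via ozonide 17 (not isolated)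
Conditions: O3, CH2Cl2, −78 °C; then Me2S, −78 °C → rt
Reagents that add atoms: ozone, [O-][O+]=O
Why: Ozonolysis with reductive work-up cleaves the only olefin, and the epoxide is inert to both ozone and dimethyl sulfide.

**Step 10**
Reactants: 18 3-[(2R)-2-methyloxiran-2-yl]propanal
Product: 19 (3R,4S)-3-methyl-4-{2-[(2R)-2-methyloxiran-2-yl]ethyl}oxetan-2-one (cis-β-lactone)
Conditions: EtCOCl (2 equiv, slow addition), O-trimethylsilylquinine (10 mol %), LiClO4, i-Pr2NEt (2.5 equiv), CH2Cl2–Et2O, −78 °C
Reagents that add atoms: propionyl chloride, CCC(=O)Cl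
Why: Alkaloid-catalysed acyl halide–aldehyde cyclocondensation (formal ketene–aldehyde [2+2]: aldol addition of the chiral ammonium Z-enolate of methylketene to the Li+-activated aldehyde, then lactonisation) should give the cis-3,4-disubstituted β-lactone with both new centres (Cα and C3') set by the catalyst, the remote epoxide centre having no influence.

**Step 11**
Reactants: 19 (3R,4S)-3-methyl-4-{2-[(2R)-2-methyloxiran-2-yl]ethyl}oxetan-2-one
Product: 20 (3R,4S)-4-[(3S)-3-hydroperoxy-4-hydroxy-3-methylbutyl]-3-methyloxetan-2-one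
Conditions: anhydrous H2O2 in Et2O (excess), H3PMo12O40 (2 mol %), 0 °C → rt
Reagents that add atoms: hydrogen peroxide, OO
Why: Molybdenum-acid-catalysed perhydrolysis of a 2,2-disubstituted epoxide, in which H2O2 attacks the activated oxirane at its tertiary carbon in a borderline SN2 event with inversion, should turn the (R)-epoxide carbon into the (S)-hydroperoxide centre C6', and the substrate holds no olefin that could be epoxidised.

**Step 12**
Reactants: 20 (3R,4S)-4-[(3S)-3-hydroperoxy-4-hydroxy-3-methylbutyl]-3-methyloxetan-2-one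
Product: 22 methyl (2R)-2-[(3R,6S)-6-(hydroxymethyl)-6-methyl-1,2-dioxan-3-yl]propanoate, via cesium carboxylate 21 (not isolated)
Conditions: Cs2CO3 (1.1 equiv), DMF (high dilution), 0 °C → rt; then MeI (1.5 equiv)
Reagents that add atoms: iodomethane, CI
Why: Proposed new method: Cs2CO3 ionises only the hydroperoxide, and the peroxy anion, an α-effect nucleophile tethered to C3', should open the β-lactone by alkyl–oxygen cleavage in a 6-exo-tet SN2 with inversion at C3' (strain release, carboxylate leaving group), because attack at the acyl carbon would need a bridged eight-membered transition state and β-elimination is stereoelectronically blocked (the C3'–O bond lies in the nodal plane of the lactone enolate); the closest known reaction types are the SN2 alkyl–oxygen opening of 4-alkyl-β-lactones by azide, sulfonamide or carboxylate nucleophiles and the base-mediated 6-exo-tet cyclisation of hydroperoxy sulfonates to 1,2-dioxanes; MeI then esterifies the released carboxylate in the same flask.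

**Step 13**
Reactants: 22 methyl (2R)-2-[(3R,6S)-6-(hydroxymethyl)-6-methyl-1,2-dioxan-3-yl]propanoate
Product: 23 methyl (2R)-2-[(3R,6S)-6-formyl-6-methyl-1,2-dioxan-3-yl]propanoate
Conditions: Dess–Martin periodinane (1.2 equiv), CH2Cl2, 0 °C → rt
Reagents that add atoms: none
Why: Dess–Martin oxidation works under near-neutral conditions that dialkyl peroxides and esters tolerate, and the aldehyde formed has no α-hydrogen, so it can neither epimerise nor eliminate.

**Step 14**
Reactants: 23 methyl (2R)-2-[(3R,6S)-6-formyl-6-methyl-1,2-dioxan-3-yl]propanoate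
Product: 24 methyl (2R)-2-[(3R,6S)-6-ethenyl-6-methyl-1,2-dioxan-3-yl]propanoate
Conditions: Ph3PCH3Br (1.2 equiv), KHMDS (1.15 equiv), THF, 0 °C; then 23, −78 → 0 °C
Reagents that add atoms: methyltriphenylphosphonium bromide, C[P+](c1ccccc1)(c1ccccc1)c1ccccc1.[Br-]
Why: Wittig methylenation, in which the non-stabilised ylide should add to the aldehyde at low temperature much faster than it deprotonates the ester or attacks the hindered O–O bond.

**Step 15**
Reactants: 24 methyl (2R)-2-[(3R,6S)-6-ethenyl-6-methyl-1,2-dioxan-3-yl]propanoate; 12 (4aR,8aS)-1,1,3,6-tetramethyl-1,4,4a,7,8,8a-hexahydronaphthalen-2-yl trifluoromethanesulfonate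
Product: 26 methyl (2R)-2-[(3R,6R)-6-methyl-6-{2-[(4aR,8aS)-1,1,3,6-tetramethyl-1,4,4a,7,8,8a-hexahydronaphthalen-2-yl]ethyl}-1,2-dioxan-3-yl]propanoate, via B-alkyl borane 25 (not isolated)
Conditions: 9-BBN-H (1.2 equiv), THF, 0 °C → rt; then 12, PdCl2(dppf) (10 mol %), aq K3PO4, DMF–THF, 45 °C
Reagents that add atoms: none
Why: Anti-Markovnikov hydroboration of the monosubstituted olefin with 9-BBN (boron ends γ to the peroxide oxygen, so no β-elimination) followed by B-alkyl Suzuki–Miyaura coupling with the enol triflate, a reaction type used on 2,6,6-trimethylcyclohexenyl triflates and compatible with 1,2-dioxanes under mild conditions, forms the C2–CH2 bond without touching any stereocentre.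

**Step 16**
Reactants: 26 methyl (2R)-2-[(3R,6R)-6-methyl-6-{2-[(4aR,8aS)-1,1,3,6-tetramethyl-1,4,4a,7,8,8a-hexahydronaphthalen-2-yl]ethyl}-1,2-dioxan-3-yl]propanoate
Product: 27 (2R)-2-[(3R,6R)-6-methyl-6-{2-[(4aR,8aS)-1,1,3,6-tetramethyl-1,4,4a,7,8,8a-hexahydronaphthalen-2-yl]ethyl}-1,2-dioxan-3-yl]propanoic acid (CNP0122760.1)
Conditions: LiOH (3 equiv), THF–H2O, 0 °C → rt; then dilute HCl to pH 4
Reagents that add atoms: lithium hydroxide, [Li+].[OH-]
Why: Mild saponification, the usual interconversion of such peroxy esters and acids, in which the carboxylate once formed resists α-deprotonation, so retro-oxa-Michael opening and epimerisation at Cα should stay slow.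

**Compound list**
1 | 1-methylcyclohexa-1,3-diene | CC1=CC=CCC1 | starting material
2 | acrolein | C=CC=O | starting material
3 | (1R,2R,4R)-1-methylbicyclo[2.2.2]oct-5-ene-2-carbaldehyde | C[C@]12C=C[C@H](CC1)C[C@H]2C=O | intermediate
4 | (1R,4R)-1-methylbicyclo[2.2.2]oct-5-en-2-one | C[C@]12C=C[C@H](CC1)CC2=O | intermediate
5 | (1R,3R,4S)-1,3-dimethylbicyclo[2.2.2]oct-5-en-2-one (3-methyl syn to the olefin bridge) | C[C@]12C=C[C@H](CC1)[C@@H](C)C2=O | intermediate
6 | (1R,4S)-1,3,3-trimethylbicyclo[2.2.2]oct-5-en-2-one | C[C@]12C=C[C@H](CC1)C(C)(C)C2=O | intermediate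
7 | (1R,6S)-3,7,7-trimethylbicyclo[4.2.0]oct-2-en-8-one | CC1=C[C@H]2C(=O)C(C)(C)[C@H]2CC1 | intermediate
8 | (1R,6S,8S)-3,7,7-trimethyl-8-(prop-1-en-2-yl)bicyclo[4.2.0]oct-2-en-8-ol | CC1=C[C@H]2[C@](O)(C(C)=C)C(C)(C)[C@H]2CC1 | intermediate
9 | potassium (1R,6S,8S)-3,7,7-trimethyl-8-(prop-1-en-2-yl)bicyclo[4.2.0]oct-2-en-8-olate | [K+].CC1=C[C@H]2[C@]([O-])(C(C)=C)C(C)(C)[C@H]2CC1 | intermediate
10 | potassium 6-(2,4-dimethyl-3-oxopent-4-en-2-yl)-3-methylcyclohex-2-en-1-ide (ring-opened allyl anion, configuration at the future C8a unchanged) | [K+].CC1=C[CH-][C@H](CC1)C(C)(C)C(=O)C(C)=C | intermediate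
11 | potassium (4aR,8aS)-1,1,3,6-tetramethyl-1,4,4a,7,8,8a-hexahydronaphthalen-2-olate | [K+].CC1=C[C@H]2CC(C)=C([O-])C(C)(C)[C@H]2CC1 | intermediate
12 | (4aR,8aS)-1,1,3,6-tetramethyl-1,4,4a,7,8,8a-hexahydronaphthalen-2-yl trifluoromethanesulfonate | CC1=C[C@H]2CC(C)=C(OS(=O)(=O)C(F)(F)F)C(C)(C)[C@H]2CC1 | intermediate
13 | (S)-2-methylglycidol, [(2S)-2-methyloxiran-2-yl]methanol | OC[C@@]1(C)CO1 | starting material
14 | (2R)-2-methylhex-5-ene-1,2-diol | OC[C@@](O)(C)CCC=C | intermediate
15 | (2R)-2-hydroxy-2-methylhex-5-en-1-yl 4-methylbenzenesulfonate | Cc1ccc(cc1)S(=O)(=O)OC[C@@](O)(C)CCC=C | intermediate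
16 | (2R)-2-(but-3-en-1-yl)-2-methyloxirane | C1O[C@]1(C)CCC=C | intermediate
17 | 3-{2-[(2R)-2-methyloxiran-2-yl]ethyl}-1,2,4-trioxolane (ozonide, epimers at the trioxolane carbon) | C1O[C@]1(C)CCC1OCOO1 | intermediate
18 | 3-[(2R)-2-methyloxiran-2-yl]propanal | C1O[C@]1(C)CCC=O | intermediate
19 | (3R,4S)-3-methyl-4-{2-[(2R)-2-methyloxiran-2-yl]ethyl}oxetan-2-one | C1O[C@]1(C)CC[C@@H]1OC(=O)[C@@H]1C | intermediate
20 | (3R,4S)-4-[(3S)-3-hydroperoxy-4-hydroxy-3-methylbutyl]-3-methyloxetan-2-one | OC[C@](OO)(C)CC[C@@H]1OC(=O)[C@@H]1C | intermediate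
21 | cesium (2R)-2-[(3R,6S)-6-(hydroxymethyl)-6-methyl-1,2-dioxan-3-yl]propanoate | [Cs+].OC[C@]1(C)CC[C@H]([C@@H](C)C([O-])=O)OO1 | intermediate
22 | methyl (2R)-2-[(3R,6S)-6-(hydroxymethyl)-6-methyl-1,2-dioxan-3-yl]propanoate | OC[C@]1(C)CC[C@H]([C@@H](C)C(=O)OC)OO1 | intermediate
23 | methyl (2R)-2-[(3R,6S)-6-formyl-6-methyl-1,2-dioxan-3-yl]propanoate | O=C[C@]1(C)CC[C@H]([C@@H](C)C(=O)OC)OO1 | intermediate
24 | methyl (2R)-2-[(3R,6S)-6-ethenyl-6-methyl-1,2-dioxan-3-yl]propanoate | C=C[C@]1(C)CC[C@H]([C@@H](C)C(=O)OC)OO1 | intermediate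
25 | methyl (2R)-2-[(3R,6R)-6-[2-(9-borabicyclo[3.3.1]nonan-9-yl)ethyl]-6-methyl-1,2-dioxan-3-yl]propanoate | B1(CC[C@]2(C)CC[C@H]([C@@H](C)C(=O)OC)OO2)C2CCCC1CCC2 | intermediate
26 | methyl (2R)-2-[(3R,6R)-6-methyl-6-{2-[(4aR,8aS)-1,1,3,6-tetramethyl-1,4,4a,7,8,8a-hexahydronaphthalen-2-yl]ethyl}-1,2-dioxan-3-yl]propanoate | CC1=C[C@H]2CC(C)=C(CC[C@]3(C)CC[C@H]([C@@H](C)C(=O)OC)OO3)C(C)(C)[C@H]2CC1 | intermediate
27 | (2R)-2-[(3R,6R)-6-methyl-6-{2-[(4aR,8aS)-1,1,3,6-tetramethyl-1,4,4a,7,8,8a-hexahydronaphthalen-2-yl]ethyl}-1,2-dioxan-3-yl]propanoic acid | CC1=C[C@H]2CC(C)=C(CC[C@]3(C)CC[C@H]([C@@H](C)C(=O)O)OO3)C(C)(C)[C@H]2CC1 | target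

**Totals**
Total step count: 16. Longest linear sequence: 10 steps (13 → 27, steps 7–16). The decalin branch needs 6 steps to reach 12.

**Steps most likely to fail**

1. Step 12 (proposed new method). Substitution at the secondary lactone carbon may be too slow. Intermolecular attack at the acyl carbon (oligomeric peresters) or base-induced C–C fragmentation of the β-hydroxy hydroperoxide could then take over.
The fallback sets out from 19 and comes back at 22, and it uses only known chemistry. Methanolysis of the β-lactone at the acyl carbon (K2CO3, MeOH, 0 °C) would give methyl (2R,3S)-3-hydroxy-2-methyl-5-[(2R)-2-methyloxiran-2-yl]pentanoate F1. Mesylation (MsCl, Et3N, CH2Cl2, −20 °C) would give methyl (2R,3S)-3-(methanesulfonyloxy)-2-methyl-5-[(2R)-2-methyloxiran-2-yl]pentanoate F2. Perhydrolysis as in step 11 would give methyl (2R,3S,6S)-6-hydroperoxy-7-hydroxy-3-(methanesulfonyloxy)-2,6-dimethylheptanoate F3. The established base-mediated 6-exo-tet displacement of a secondary sulfonate by a hydroperoxide (Cs2CO3, DMF, 0 °C) would then close the dioxane with the same inversion at C3' and give 22.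

2. Step 6 (key step). The ring-opened allyl anion may shed the whole side chain (anionic [2+2] cycloreversion through cleavage of the C8a–C1 bond). It may also recombine through its methyl-bearing terminus, or be lost by proton transfer or anionic polymerisation of the enone.
The fallback sets out from 6 and comes back at 12, and it makes steps 4 and 5 unnecessary. Lanthanide-assisted addition of isopropenylmagnesium bromide to the hindered ketone from the face of the olefin bridge would give (1R,2S,4S)-1,3,3-trimethyl-2-(prop-1-en-2-yl)bicyclo[2.2.2]oct-5-en-2-ol F4. With KH/18-crown-6 its potassium alkoxide would undergo the concerted anionic oxy-Cope [3,3] shift, with no free carbanion, to the same enolate 11. Triflation with PhNTf2 then gives 12.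

3. Step 15. Pd(0) or phosphine may insert into or reduce the O–O bond. Transmetalation and reductive elimination at the doubly flanked tetrasubstituted triflate may be so slow that the borane is lost by protodeboronation or β-hydride elimination.
The fallback sets out from 12 and 23 and comes back at 26, and the peroxide meets neither palladium nor borane.
   - Methoxycarbonylation of 12 (Pd(OAc)2, PPh3, CO, MeOH, Et3N, DMF) would give methyl (4aR,8aS)-1,1,3,6-tetramethyl-1,4,4a,7,8,8a-hexahydronaphthalene-2-carboxylate F5.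
   - DIBAL-H reduction would give [(4aR,8aS)-1,1,3,6-tetramethyl-1,4,4a,7,8,8a-hexahydronaphthalen-2-yl]methanol F6.
   - PPh3·HBr would give {[(4aR,8aS)-1,1,3,6-tetramethyl-1,4,4a,7,8,8a-hexahydronaphthalen-2-yl]methyl}triphenylphosphonium bromide F7.
   - Wittig reaction of its ylide (NaHMDS, THF, −78 °C) with 23 would give methyl (2R)-2-[(3R,6S)-6-methyl-6-{(E)-2-[(4aR,8aS)-1,1,3,6-tetramethyl-1,4,4a,7,8,8a-hexahydronaphthalen-2-yl]ethenyl}-1,2-dioxan-3-yl]propanoate F8; the olefin geometry is irrelevant.
   - Diimide (dipotassium azodicarboxylate, AcOH, MeOH) would reduce only the disubstituted olefin and leave the peroxide and the tri- and tetrasubstituted olefins, giving 26.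

**Further compounds**
F1 | step 12 | methyl (2R,3S)-3-hydroxy-2-methyl-5-[(2R)-2-methyloxiran-2-yl]pentanoate | C1O[C@]1(C)CC[C@H](O)[C@@H](C)C(=O)OC
F2 | step 12 | methyl (2R,3S)-3-(methanesulfonyloxy)-2-methyl-5-[(2R)-2-methyloxiran-2-yl]pentanoate | C1O[C@]1(C)CC[C@H](OS(C)(=O)=O)[C@@H](C)C(=O)OC
F3 | step 12 | methyl (2R,3S,6S)-6-hydroperoxy-7-hydroxy-3-(methanesulfonyloxy)-2,6-dimethylheptanoate | OC[C@](OO)(C)CC[C@H](OS(C)(=O)=O)[C@@H](C)C(=O)OC
F4 | step 6 | (1R,2S,4S)-1,3,3-trimethyl-2-(prop-1-en-2-yl)bicyclo[2.2.2]oct-5-en-2-ol | C[C@]12C=C[C@H](CC1)C(C)(C)[C@@]2(O)C(C)=C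
F5 | step 15 | methyl (4aR,8aS)-1,1,3,6-tetramethyl-1,4,4a,7,8,8a-hexahydronaphthalene-2-carboxylate | CC1=C[C@H]2CC(C)=C(C(=O)OC)C(C)(C)[C@H]2CC1
F6 | step 15 | [(4aR,8aS)-1,1,3,6-tetramethyl-1,4,4a,7,8,8a-hexahydronaphthalen-2-yl]methanol | CC1=C[C@H]2CC(C)=C(CO)C(C)(C)[C@H]2CC1
F7 | step 15 | {[(4aR,8aS)-1,1,3,6-tetramethyl-1,4,4a,7,8,8a-hexahydronaphthalen-2-yl]methyl}triphenylphosphonium bromide | CC1=C[C@H]2CC(C)=C(C[P+](c3ccccc3)(c3ccccc3)c3ccccc3)C(C)(C)[C@H]2CC1.[Br-]
F8 | step 15 | methyl (2R)-2-[(3R,6S)-6-methyl-6-{(E)-2-[(4aR,8aS)-1,1,3,6-tetramethyl-1,4,4a,7,8,8a-hexahydronaphthalen-2-yl]ethenyl}-1,2-dioxan-3-yl]propanoate | CC1=C[C@H]2CC(C)=C(/C=C/[C@]3(C)CC[C@H]([C@@H](C)C(=O)OC)OO3)C(C)(C)[C@H]2CC1
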